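(All runs stem from a simulated flask with constants of no real substance; scatter was added.)

The reading falls at 3.0 min. The meeting took this flask, with second end groups dosed into first end groups, and the three runs before it.

| setting | spring | winter | dawn | flask |
|---|---|---|---|---|
| first end groups | 0.20 mM | 0.20 mM | 0.40 mM | 0.20 mM |
| second end groups | 0.31 mM (fed, over 0.20 s) | 0.48 mM (fed, over 0.20 s) | 0.22 mM (fed, over 0.20 s) | 0.220 mM (fed, over 0.20 s) |
| remark | run made earlier; the fed solution adds 0.50 times the starting volume | run made earlier; the fed solution adds 0.50 times the starting volume | run made earlier; the fed solution adds 0.50 times the starting volume | the fed solution adds 0.50 times the starting volume |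
| time |  |  |  | 3.0 min |

- spring (time / min: links / %, first end groups / %): 0.167: 91.8, 7.7; 0.500: 98.2, 2.8; 0.833: 98.2, 1.1; 1.33: 98.5, 1.4; 2.00: 98.8, 0.8; 2.50: 98.6, 0.5; 3.00: 98.1, 1.5
- winter (time / min: links / %, first end groups / %): 0.417: 99.5, 0; 0.833: 100.5, 0; 1.33: 99.8, 0.2; 1.50: 100.2, 0; 2.00: 99.8, 0; 2.50: 99.7, 0.7; 3.00: 100.8, 0.4
- dawn (time / min: links / %, first end groups / %): 0.667: 51.1, 48.8; 1.33: 51.4, 47.4; 2.00: 50.5, 47.4; 2.50: 51.2, 47.1; 3.00: 50.4, 46.2

(each reading ± 0.5 percentage points)

- charges are per starting volume, the dose included; the dosed solution carries all of it
- reactions considered so far: first end groups + second end groups -> links; first end groups -> decomposition product; second end groups -> decomposed reagent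
- the reaction counts as stopped when no species that holds the first end groups changes by six tenths of a point or more over the second half of the time

- which holds at 3.0 min: what has brought the reaction to rest, or that it has not come to rest (it is still moving / the second end groups has run out first / all of the first end groups has reacted / forward and back rates have come level)
- amount of links at 3.0 min, in percent of the first end groups charged
- amount of links if the flask were left three thousand times as long, in percent of the first end groups charged

The chair noted that in the dawn run links stood flat near 50.9%. Dawn had 0.550 equivalents of second end groups, and free first end groups stood at 46.2% at the last reading.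

I argued for freezing one thing. Linking and decay are both first order in second end groups, so that concentration cancels from their ratio. Let x be the free fraction of the first charge, L the links as a fraction, and e the equivalents. Setting aside the decay of first end groups, x = 1 − L. Each link then costs w/x of extra second end groups, where w is a selectivity factor, constant within one flask. Summed up to the point where second end groups are gone, e = L + w ln(1/x).

The waste constant is w times the charge of first end groups, and the dawn readings, with their scatter, put it near 0.0229 mM. For this flask that means w = 0.115 at e = 1.10.

Try x = w. The slope of the balance there is 2, so one Newton step gives L = 86.9%. Second end groups would be the limiting reagent despite the excess. Dawn's links held flat while free first end groups drifted from 48.8% to 46.2%, so I kept that figure for the long flask.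

The forecast said the second end groups has run out first, with 86% and 86%, slightly below my figure, holding that “the second end groups also decompose in competition with linking”.

The flask gives the second end groups has run out first, with 0% of them left, and links at 85.6% and 85.6%.

    first end groups + second end groups → links (k = 3030 M⁻¹ s⁻¹)
    first end groups → decomposition product (k = 3.15 × 10⁻⁴ s⁻¹)
    second end groups → decomposed reagent (k = 0.0510 s⁻¹)

At 0.0301 min in this flask linking used second end groups 4.5 times as fast as their decay. The rule calls that ratio x/w, so it falls as first end groups are used: with 13.6% free at 3.00 min and w from dawn it reckons lower, at 1.18, though second end groups then stand at 0%.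

The neighbouring flask with 0.055 mM of second end groups has e = 0.275. Taking L near e/(1+w) for the logarithm, the rule gives 24.3%. Computed, that flask holds 24.0% links and 71.8% free first end groups.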